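**Hand constants.** Take your constants by hand from the runs before integrating anything: you want a quick number, and your hunch is more catalyst, more target.

| flask | starting material | reagent | free catalyst | remark | time |
|---|---|---|---|---|---|
| theta | 0.30 M | 0.15 M | 14 mM | run made earlier |  |
| delta | 0.30 M | 0.15 M | 340 mM | run made earlier |  |
| Thursday's | 0.30 M | 0.150 M | 25 mM |  | 30 min |
| Sunday's | 0.30 M | 0.150 M | 50 mM |  | 30 min |
| Saturday's | 0.30 M | 0.150 M | 100 mM |  | 30 min |
| Monday's | 0.30 M | 0.150 M | 200 mM |  | 30 min |
| Tuesday's | 0.30 M | 0.150 M | 400 mM |  | 30 min |

- theta (time / min: target / %, starting material / %): 3.00: 0, 95; 6.00: 1, 98; 10.0: 2, 97; 12.0: 1, 92; 15.0: 5, 93; 20.0: 1, 89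
- delta (time / min: target / %, starting material / %): 3.00: 0, 0; 6.00: 7, 0; 10.0: 16, 0; 12.0: 15, 2; 15.0: 18, 0; 20.0: 24, 0

(standard deviation of a reading: 2 percentage points)

- "hardly changes" means that all values lie within two and a half points (for a concentration: within two and a half percent of the largest)

- amount of target at the end, in percent of the starting material charged for Thursday's, Sunday's, Saturday's, Monday's, Tuesday's, in this order
- the shape of the row from first to last (falls, then rises / rises all the way / hardly changes / rises, then falls / falls all the way)

**Turnover rate.** Start with theta. Starting material reads 5.00 % down at 3.00 min, and the catalyst charge is 4.67 % of the starting material charge, so assume each catalyst takes up one starting material at once. Count the loss at 20.0 min in catalyst equivalents and subtract that first one. This gives f, the turnovers per catalyst per minute: 0.0679 min⁻¹, a reading carrying the scatter of 2 percentage points.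

**Delta's brake.** In delta the catalyst exceeds both charges, so treat the reagent charge as parked on catalyst and draining first-order into target. The 24 % at 20.0 min gives a release constant κ = 0.0327 min⁻¹, about half of f. Suspect free catalyst C, which is the spare charge plus what each target sets free, on average 76.0 mM in delta. Let the release run as f over one plus C/K. Delta's reading then gives K = 70.7 mM, the brake level: the free catalyst at which release falls to half of f.

**Two rounds.** Tuesday's flask starts with 100 mM of catalyst spare over the starting material, and in this reckoning that C gives 28.5 % target. Put half of that target back in as freed catalyst and go round again: 24.5 %. Monday's catalyst charge is less than the starting material charge, so assume leftover starting material takes up freed catalyst and the brake stays off: 43.5 %. Assume that at the low end of the row target grows with the catalyst charge, and commit to a row that rises, then falls.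

**Forecast, result.** The forecast reads 10 %, 21 %, 29 %, 31 %, 31.5 %, rises all the way: “The rise flattens at high catalyst.”

The flask gives 9.40 %, 18.6 %, 31.6 %, 33.3 %, 22.6 %: rises, then falls.

    starting material + free catalyst → catalyst intermediate A (k = 49.0 L mol⁻¹ min⁻¹)
    reagent + catalyst intermediate A → catalyst intermediate B (k = 36.0 L mol⁻¹ min⁻¹)
    catalyst intermediate B ⇌ by-product + catalyst intermediate C (K = 0.480 M, k = 0.0550 min⁻¹)
    catalyst intermediate C ⇌ free catalyst + target (K = 0.320 M, k = 0.290 min⁻¹)
    target → over-reaction product (k = 0.00570 min⁻¹)

**The return.** Monday's flask stands 10 points below my figure, and the row turns at 170 mM. Part of the fall is free catalyst taking target back into catalyst intermediate C. Remove that return from both flasks and the change from Monday's to Tuesday's goes from −11 points to 0.074 points, the largest single effect there, not the whole story. Tuesday's flask holds 175 mM free catalyst at 30.0 min, a brake factor, one plus C/K, of 3.48. Monday's flask holds 10.7 mM, a brake factor of 1.15.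

The readings are simulated with made-up constants, and the scatter is random.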